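| flask | starting material | reagent | free catalyst | impurity | remark |
|---|---|---|---|---|---|
| Wednesday's | 20 mM | 36 mM | 40 µM | 12 µM | run made earlier |
| Tuesday's | 20 mM | 36 mM | 40 µM | 46 µM | run made earlier |
| Thursday's | 20 mM | 72 mM | 40 µM | 23 µM | run made earlier |
| flask | 20 mM | 36.0 mM | 40 µM | 23 µM |  |

| run | time / h | target / % | starting material / % |
|---|---|---|---|
| Wednesday's | 1.00 | 0 | 92.2 |
| Wednesday's | 2.00 | 0.7 | 86.0 |
| Wednesday's | 3.00 | 1.8 | 80.1 |
| Wednesday's | 4.00 | 3.4 | 76.7 |
| Wednesday's | 5.00 | 4.8 | 72.2 |
| Wednesday's | 6.00 | 7.4 | 69.3 |
| Tuesday's | 1.00 | 0.2 | 99.8 |
| Tuesday's | 2.00 | 0 | 98.9 |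
| Tuesday's | 3.00 | 0.3 | 98.9 |
| Tuesday's | 4.00 | 0 | 98.9 |
| Tuesday's | 5.00 | 1.6 | 98.5 |
| Tuesday's | 6.00 | 0.3 | 98.1 |
| Thursday's | 1.33 | 0.2 | 93.8 |
| Thursday's | 2.50 | 1.4 | 87.8 |
| Thursday's | 4.00 | 3.1 | 83.6 |
| Thursday's | 5.00 | 3.6 | 79.9 |
| Thursday's | 6.00 | 5.6 | 77.3 |

(standard deviation of a reading: 0.5 percentage points)

- the analysis behind the earlier runs scatters by 0.5 percentage points, standard deviation
- no earlier run changes the charge of free catalyst; that part of a forecast is a guess

* apparent order in free catalyst when 30% of the starting material are converted (percent change of the rate of making target for one percent more free catalyst charged)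
* apparent order in reagent when 30% of the starting material are converted (percent change of the rate of making target for one percent more reagent charged)

1. Early times show the impurity at work. Wednesday's run, with 12 µM impurity, fell to 92.2% starting material within 1.00 h, but Tuesday's run, charged with more impurity than free catalyst, still held 98.1% at 6.00 h.

2. The impurity therefore reads as a titrant of the catalyst, one for one (stoichiometric poisoning). In the flask, by this reckoning, 17.0 µM of catalyst should remain, so 42.5% of the charge should survive. This is the surviving share: catalyst charged minus impurity, over catalyst charged.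

3. As a check, Thursday's loss rate up to its first reading over Wednesday's reads 0.598, with 72 mM reagent against 36 mM, and the remaining catalyst stands in the ratio 0.607.

4. The zero of the scale is order one, that of a rate proportional to the catalyst charged with nothing deducted. In the flask the impurity is a fixed deduction, so added catalyst joins the survivors, and for a rate proportional to them the reckoned order is one over the surviving share: 2.35.

5. For whoever takes over: the flask was charged with starting material, reagent in excess, catalyst and impurity. Later it should lose starting material as Thursday's run did, with the same 17.0 µM reckoned to remain. Leave the catalyst charge alone, because by this reckoning one percent more moves the rate 2.35 percent.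

6. The forecast gives 2.3 in catalyst, on the ground that “loss scales with catalyst left after the impurity titrates it”, and 0.7 in reagent.

The flask gives 2.4 in free catalyst and 0.79 in reagent.

    reagent + free catalyst + intermediate ⇌ free catalyst + target (K = 535 /M, k = 21.6 /M²/s)
    starting material + free catalyst ⇌ free catalyst + intermediate (K = 0.880, k = 0.799 /M/s)
    free catalyst + impurity → spent catalyst (k = 153 /M/s)

Free catalyst makes up 42.5% of the catalyst charged at 9.18 h, and the surviving share was 42.5%. The surviving share of Wednesday's run is 70.0%, and the fall of its starting material, read as 7.8 percentage points in 1.00 h, scaled by the two shares, puts the flask at 96.2% starting material at 0.800 h. The flask then holds 95.8% starting material.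

The runs stem from a simulated flask for substances that don't exist; scatter was added.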